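**Assumptions.** (i) Eel acetylcholinesterase hydrolyses the meso diacetate to the (1R,4S)-monoacetate. (ii) The aldol in Step 15 gives both C7 epimers with C8 trans to the C13 chain. The epimers are separated as acetates in Step 16.

## Retrosynthetic overview
1. Target ← Johnson α-iodination of the C10–H enone **19** (last step, so the base-sensitive iodoenone is not carried through).
2. **19** ← C7 acetylation of the aldol adduct **18**. **18** comes from the lithium alkoxide/enolate dianion of (S)-4-hydroxy-4-[(Z)-octenyl]cyclopentenone **12** and the Z-enal **17**. C8 is set trans to the C13 chain, and the C7 epimers are separated.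
3. **12** ← anti-selective propargylzinc 1,2-addition to (R)-4-acetoxycyclopentenone **6**, then Z-semihydrogenation, deacetylation and oxidation of C9. C4 chirality is transferred 1,3 to the quaternary carbinol C12.
4. **6** ← esterase desymmetrization of meso-3,5-diacetoxycyclopentene. The five-membered ring is already present in cyclopentadiene (**1**) and is carried through. The only other ring made is the transient endoperoxide (**2**) from the [4+2] with ¹O₂, which is cleaved to the diol.

## Route

**Step 1**
Reactants: **1** cyclopentadiene (freshly cracked)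
Product: **2** 2,3-dioxabicyclo[2.2.1]hept-5-ene
Conditions: O₂, rose bengal, hν, MeOH, –20 °C
Reagents that add atoms: O₂ (O=O)
Why: Photooxygenation is a suprafacial [4+2] cycloaddition of singlet O₂ across C1/C4, which fixes the cis-1,4 oxygen relationship.

**Step 2**
Reactants: **2**
Product: **3** cis-cyclopent-4-ene-1,3-diol (meso)
Conditions: thiourea, MeOH, 0 °C → rt
Reagents that add atoms: none
Why: Thiourea reduces the O–O bond without touching the alkene, giving the cis diol.

**Step 3**
Reactants: **3**
Product: **4** cis-3,5-diacetoxycyclopentene (meso)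
Conditions: Ac₂O, pyridine, DMAP (cat.), CH₂Cl₂, 0 °C
Reagents that add atoms: Ac₂O (CC(=O)OC(C)=O)
Why: Simple esterification gives the achiral meso substrate for desymmetrization.

**Step 4**
Reactants: **4**
Product: **5** (1R,4S)-4-hydroxycyclopent-2-en-1-yl acetate
Conditions: electric eel acetylcholinesterase, 0.1 M phosphate buffer pH 7.0, 25 °C (pH-stat with NaOH)
Reagents that add atoms: none (water supplies only H)
Why: The esterase (a hydrolase) selectively hydrolyses one of the two enantiotopic acetates of the meso diacetate, which sets the first stereocenters with high ee.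

**Step 5**
Reactants: **5**
Product: **6** (1R)-4-oxocyclopent-2-en-1-yl acetate, i.e. (R)-4-acetoxycyclopent-2-en-1-one
Conditions: Dess–Martin periodinane, NaHCO₃, CH₂Cl₂, 0 °C → rt (product used crude and promptly)
Reagents that add atoms: none
Why: Buffered DMP oxidizes the allylic secondary alcohol without epimerizing C4 or eliminating the acetate; the C4-acetoxy carbon (R) becomes C9 of the target.

**Step 6**
Reactants: **7** oct-2-yn-1-ol
Product: **8** 1-bromooct-2-yne
Conditions: PBr₃, Et₂O, pyridine (cat.), 0 °C
Reagents that add atoms: PBr₃ (BrP(Br)Br)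
Why: Conversion of a primary propargylic alcohol to the bromide, the precursor to the propargyl/allenylzinc reagent.

**Step 7**
Reactants: **6**, **8**
Product: **9** (1R,4S)-4-hydroxy-4-(oct-2-yn-1-yl)cyclopent-2-en-1-yl acetate
Conditions: Zn dust, THF/sat. aq. NH₄Cl, 0 °C → rt
Reagents that add atoms: none (8 is the coupling partner)
Why: In this Barbier-type addition the allenylzinc adds 1,2 to the enone C=O through an S_E2′ six-membered transition state, giving the homopropargylic alcohol. It attacks anti to the C4-OAc, which sets the quaternary carbinol (C12: O cis to OAc, chain trans). Any allenyl or syn isomers are removed by chromatography.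

**Step 8**
Reactants: **9**
Product: **10** (1R,4S)-4-hydroxy-4-[(2Z)-oct-2-en-1-yl]cyclopent-2-en-1-yl acetate
Conditions: H₂ (1 atm), Lindlar catalyst, quinoline, EtOAc, 23 °C
Reagents that add atoms: none (H₂ adds only H)
Why: Syn-hydrogenation on poisoned Pd stops at the cis alkene, giving the 14Z olefin; the isolated cyclopentene is too hindered to be reduced.

**Step 9**
Reactants: **10**
Product: **11** (1S,4R)-1-[(2Z)-oct-2-en-1-yl]cyclopent-2-ene-1,4-diol
Conditions: K₂CO₃, MeOH, 0 °C → rt
Reagents that add atoms: none
Why: Methanolysis removes the secondary acetate, and all stereocenters and the Z-olefin are untouched.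

**Step 10**
Reactants: **11**
Product: **12** (4S)-4-hydroxy-4-[(2Z)-oct-2-en-1-yl]cyclopent-2-en-1-one
Conditions: Dess–Martin periodinane, NaHCO₃, CH₂Cl₂, 0 °C
Reagents that add atoms: none
Why: The hindered tertiary allylic alcohol is inert to DMP, so only the secondary allylic alcohol is oxidized, with no Dauben-type transposition. This gives the C12-quaternary 4-hydroxycyclopentenone of known absolute configuration.

**Step 11**
Reactants: **13** hex-5-ynoic acid
Product: **14** 7-hydroxyhept-5-ynoic acid
Conditions: n-BuLi (2.2 equiv), THF, –78 → 0 °C; then (CH₂O)ₙ (cracked), 0 °C → rt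
Reagents that add atoms: formaldehyde (C=O)
Why: The carboxylate/acetylide dianion adds at the acetylide carbon to formaldehyde, adding the C7 carbon.

**Step 12**
Reactants: **14**
Product: **15** methyl 7-hydroxyhept-5-ynoate
Conditions: MeI, K₂CO₃, DMF, rt
Reagents that add atoms: MeI (CI)
Why: Carboxylate O-alkylation under mild base leaves the propargylic alcohol untouched.

**Step 13**
Reactants: **15**
Product: **16** methyl (5Z)-7-hydroxyhept-5-enoate
Conditions: H₂, Lindlar catalyst, quinoline, EtOAc, 23 °C
Reagents that add atoms: none
Why: Syn-semihydrogenation of the alkyne gives the Z-allylic alcohol that defines the 5Z olefin.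

**Step 14**
Reactants: **16**
Product: **17** methyl (5Z)-7-oxohept-5-enoate
Conditions: Dess–Martin periodinane, NaHCO₃, CH₂Cl₂, 0 °C (used immediately)
Reagents that add atoms: none
Why: Mild buffered oxidation avoids Z→E isomerization of the enal.

**Step 15**
Reactants: **12**, **17**
Product: **18** methyl (5Z,7S,8R,12R,14Z)-7,12-dihydroxy-9-oxoprosta-5,10,14-trien-1-oate (drawn as the desired C7 epimer; the 7R epimer forms alongside)
Conditions: LDA (2.2 equiv), THF, –78 °C, 30 min; then 17, –78 °C; quench with sat. NH₄Cl at –78 °C
Reagents that add atoms: none (17 is the electrophile)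
Why: In this dianion aldol the O–Li group suppresses β-elimination of the C12 oxygen. The aldehyde is delivered syn to the lithium alkoxide and anti to the C13 chain, so C8 ends up trans to C13; C7 forms as a mixture of epimers.

**Step 16**
Reactants: **18** (C7 epimer mixture)
Product: **19** methyl (5Z,7S,8R,12R,14Z)-7-acetoxy-12-hydroxy-9-oxoprosta-5,10,14-trien-1-oate
Conditions: Ac₂O, pyridine, DMAP (cat.), CH₂Cl₂, 0 °C; then silica/HPLC separation of the C7 epimers
Reagents that add atoms: Ac₂O (CC(=O)OC(C)=O)
Why: The secondary C7-OH is acetylated chemoselectively over the hindered tertiary C12-OH (no base strong enough to cause elimination of the β-acetoxy ketone). The robust acetates are then separated to give the single 7S diastereomer.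

**Step 17**
Reactants: **19**
Product: **20** target, methyl (5Z,7S,8R,12S,14Z)-7-acetoxy-12-hydroxy-10-iodo-9-oxoprosta-5,10,14-trien-1-oate
Conditions: I₂, pyridine/CH₂Cl₂ (1:1), 0 °C → rt; then Na₂S₂O₃ wash
Reagents that add atoms: I₂ (II)
Why: Johnson α-iodination proceeds by conjugate addition of pyridine, iodination of the enolate and elimination; it installs C10–I without affecting the acetate, the free tertiary alcohol or the Z-olefins.

## Compound list
1 | cyclopentadiene | C1C=CC=C1 | starting material
2 | 2,3-dioxabicyclo[2.2.1]hept-5-ene | C1=CC2CC1OO2 | intermediate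
3 | cis-cyclopent-4-ene-1,3-diol (meso) | O[C@H]1C=C[C@@H](O)C1 | intermediate
4 | cis-3,5-diacetoxycyclopentene (meso) | CC(=O)O[C@H]1C=C[C@@H](OC(C)=O)C1 | intermediate
5 | (1R,4S)-4-hydroxycyclopent-2-en-1-yl acetate | CC(=O)O[C@H]1C=C[C@@H](O)C1 | intermediate
6 | (1R)-4-oxocyclopent-2-en-1-yl acetate | CC(=O)O[C@H]1C=CC(=O)C1 | intermediate
7 | oct-2-yn-1-ol | CCCCCC#CCO | starting material
8 | 1-bromooct-2-yne | CCCCCC#CCBr | intermediate
9 | (1R,4S)-4-hydroxy-4-(oct-2-yn-1-yl)cyclopent-2-en-1-yl acetate | CC(=O)O[C@H]1C=C[C@](O)(CC#CCCCCC)C1 | intermediate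
10 | (1R,4S)-4-hydroxy-4-[(2Z)-oct-2-en-1-yl]cyclopent-2-en-1-yl acetate | CC(=O)O[C@H]1C=C[C@](O)(C/C=C\CCCCC)C1 | intermediate
11 | (1S,4R)-1-[(2Z)-oct-2-en-1-yl]cyclopent-2-ene-1,4-diol | O[C@H]1C=C[C@](O)(C/C=C\CCCCC)C1 | intermediate
12 | (4S)-4-hydroxy-4-[(2Z)-oct-2-en-1-yl]cyclopent-2-en-1-one | O=C1C=C[C@](O)(C/C=C\CCCCC)C1 | intermediate
13 | hex-5-ynoic acid | C#CCCCC(=O)O | starting material
14 | 7-hydroxyhept-5-ynoic acid | OCC#CCCCC(=O)O | intermediate
15 | methyl 7-hydroxyhept-5-ynoate | OCC#CCCCC(=O)OC | intermediate
16 | methyl (5Z)-7-hydroxyhept-5-enoate | OC/C=C\CCCC(=O)OC | intermediate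
17 | methyl (5Z)-7-oxohept-5-enoate | O=C/C=C\CCCC(=O)OC | intermediate
18 | aldol adduct (7S,8R,12R) | CCCCC/C=C\C[C@@]1(O)C=CC(=O)[C@@H]1[C@H](/C=C\CCCC(=O)OC)O | intermediate
19 | 7-acetoxy-7,8-dihydro-10-deiodo compound (7S,8R,12R) | CCCCC/C=C\C[C@@]1(O)C=CC(=O)[C@@H]1[C@H](/C=C\CCCC(=O)OC)OC(C)=O | intermediate
20 | 7-acetoxy-7,8-dihydroiodovulone I | CCCCC/C=C\C[C@@]1(O)C=C(I)C(=O)[C@@H]1[C@H](/C=C\CCCC(=O)OC)OC(C)=O | target

## Totals
- Total steps: 17 (including the 5-step side-chain preparations: 1 for bromide 8 and 4 for aldehyde 17).
- Longest linear sequence: 12 steps (Steps 1–5, 7–10, 15–17), counted from cyclopentadiene.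

## Three steps most likely to fail
1. **Step 15 (dianion aldol).** Risks are a poor C7 ratio, retro-aldol, or Z→E isomerization of the enal.
   Fallback: protect C12-OH as its TES ether, form the silyl dienol ether (TESOTf, Et₃N) and run a Mukaiyama aldol with 17 (BF₃·OEt₂, –78 °C). Resolve the C7 epimers by lipase-catalysed acetylation.
2. **Step 7 (propargylzinc addition).** Risks are homopropargyl/allenyl regioselectivity or syn (wrong-face) addition guided by the acetate.
   Fallback: convert 6 to the (R)-4-OTBS enone and add allylMgBr/CeCl₃ anti to OTBS. Then build the Z-olefin by Z-selective cross-metathesis with 1-heptene, which removes the alkyne/Lindlar pair.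
3. **Step 17 (Johnson iodination).** Risks are a sluggish reaction next to the quaternary C12, or β-elimination/C8 epimerization of the acetoxy ketone under pyridine.
   Fallback: iodinate earlier, at the stage of 12 (I₂, pyridine or I₂/TMSN₃), then run the dianion aldol and acetylation on the 2-iodoenone.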